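**Retrosynthetic overview**
1. Target 18 comes from the bis-silyl flavanone 17 by buffered fluoride cleavage of both aryl silyl ethers.
2. 17 is disconnected at C4–C4a (Parham cyclisation of the bromo aryl ether 14). The strategy rests on C4a of ring A lying ortho to O1 and para to the C7 oxygen: a bromine placed there by directed lithiation fixes where C4 is attached, and the acylation is then done by an aryllithium, without the acid that would cyclise the C8 geranyl chain onto a neighbouring oxygen.
3. 14 is disconnected at O1–C2: Mitsunobu etherification of phenol 9 with the (R)-β-hydroxy Weinreb amide 13, with inversion to 2S.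
4. 9 comes from resorcinol (two MOM-directed lithiations place geranyl at the future C8 and bromine at the future C4a, then MOM removal and silylation of the less hindered oxygen). 13 comes from ethyl 3-(4-hydroxyphenyl)-3-oxopropanoate (silylation, Noyori hydrogenation, aminolysis).
5. Ring order: rings A and B are carried in as benzene rings; ring C is the only ring formed, in step 10.

Key step: step 10

Assumption: geranyl bromide is used as the pure 2E isomer, so the 2E alkene is carried through unchanged. Abbreviations: geranyl = (2E)-3,7-dimethylocta-2,6-dien-1-yl, TBS = tert-butyldimethylsilyl, MOM = methoxymethyl.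

**Route**

Step 1
Reactants: 1 resorcinol
Product: 2 1,3-bis(methoxymethoxy)benzene
Conditions: NaH, MOMCl, DMF, 0 °C to rt
Reagents that add atoms: chloromethyl methyl ether (MOMCl), COCCl
Why: Williamson-type O-alkylation of the bis-phenoxide installs two MOM acetals that serve both as protecting groups and as directing groups for the two lithiations that follow.

Step 2
Reactants: 2 1,3-bis(methoxymethoxy)benzene; 3 geranyl bromide
Product: 5 2-geranyl-1,3-bis(methoxymethoxy)benzene, via 2-lithio-1,3-bis(methoxymethoxy)benzene 4 (not isolated)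
Conditions: n-BuLi, THF, 0 °C to rt; then 3, −78 °C to rt
Reagents that add atoms: none
Why: Directed ortho-metalation occurs at the carbon flanked by both OMOM groups, and the aryllithium should displace the primary allylic bromide in an SN2 sense (the γ-carbon is fully substituted), keeping the 2E geometry.

Step 3
Reactants: 5 2-geranyl-1,3-bis(methoxymethoxy)benzene
Product: 7 1-bromo-3-geranyl-2,4-bis(methoxymethoxy)benzene, via 4-lithio-2-geranyl-1,3-bis(methoxymethoxy)benzene 6 (not isolated)
Conditions: n-BuLi, TMEDA, THF, −20 to 0 °C; then BrCCl2CCl2Br, −78 °C to rt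
Reagents that add atoms: 1,2-dibromo-1,1,2,2-tetrachloroethane, BrC(Cl)(Cl)C(Cl)(Cl)Br
Why: A second directed ortho-metalation can only occur at the ring position next to an OMOM group, and bromine transfer from the polyhalide to the aryllithium puts the halogen at the future C4a without exposing the alkenes to an electrophilic brominating agent.

Step 4
Reactants: 7 1-bromo-3-geranyl-2,4-bis(methoxymethoxy)benzene
Product: 8 4-bromo-2-geranylbenzene-1,3-diol
Conditions: HCl (3 M aq., substoichiometric), MeOH, rt to 40 °C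
Reagents that add atoms: none
Why: Acid-catalysed acetal exchange with methanol removes both aryl MOM groups under dilute, mild conditions that should be too weak to protonate the trisubstituted alkenes of the geranyl chain.

Step 5
Reactants: 8 4-bromo-2-geranylbenzene-1,3-diol
Product: 9 6-bromo-3-(tert-butyldimethylsilyloxy)-2-geranylphenol
Conditions: TBSCl (1.0 equiv), imidazole, CH2Cl2, −20 to 0 °C
Reagents that add atoms: tert-butyldimethylsilyl chloride (TBSCl), CC(C)(C)[Si](C)(C)Cl
Why: Sterically controlled monosilylation should take place at the hydroxyl flanked by geranyl and hydrogen in preference to the one wedged between geranyl and bromine, which is left free as the future O1.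

Step 6
Reactants: 10 ethyl 3-(4-hydroxyphenyl)-3-oxopropanoate
Product: 11 ethyl 3-[4-(tert-butyldimethylsilyloxy)phenyl]-3-oxopropanoate
Conditions: TBSCl, imidazole, DMF, 0 °C to rt
Reagents that add atoms: tert-butyldimethylsilyl chloride (TBSCl), CC(C)(C)[Si](C)(C)Cl
Why: Silylation of the phenol is much faster than O-silylation of the β-keto ester enol and masks the acidic 4'-OH for the organometallic steps.

Step 7
Reactants: 11 ethyl 3-[4-(tert-butyldimethylsilyloxy)phenyl]-3-oxopropanoate
Product: 12 ethyl (3R)-3-[4-(tert-butyldimethylsilyloxy)phenyl]-3-hydroxypropanoate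
Conditions: H2 (50 atm), RuCl2[(S)-BINAP] (1 mol%), EtOH, 60 °C
Reagents that add atoms: none
Why: Noyori asymmetric hydrogenation of the chelating β-keto ester sets the carbinol centre under ligand control, the (S)-diphosphine delivering hydride to the face that gives the (R) alcohol (the descriptor is opposite to that of the alkyl series because aryl outranks CH2CO2Et).

Step 8
Reactants: 12 ethyl (3R)-3-[4-(tert-butyldimethylsilyloxy)phenyl]-3-hydroxypropanoate
Product: 13 (3R)-3-[4-(tert-butyldimethylsilyloxy)phenyl]-3-hydroxy-N-methoxy-N-methylpropanamide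
Conditions: MeNHOMe·HCl, i-PrMgCl, THF, −20 to 0 °C
Reagents that add atoms: N,O-dimethylhydroxylamine hydrochloride, CNOC.Cl
Why: Aminolysis of the ester by the magnesium amide of N,O-dimethylhydroxylamine gives the Weinreb amide directly, the β-hydroxyl being carried as its magnesium alkoxide at a temperature too low for retro-aldol cleavage.

Step 9
Reactants: 9 6-bromo-3-(tert-butyldimethylsilyloxy)-2-geranylphenol; 13 (3R)-3-[4-(tert-butyldimethylsilyloxy)phenyl]-3-hydroxy-N-methoxy-N-methylpropanamide
Product: 14 (3S)-3-[6-bromo-3-(tert-butyldimethylsilyloxy)-2-geranylphenoxy]-3-[4-(tert-butyldimethylsilyloxy)phenyl]-N-methoxy-N-methylpropanamide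
Conditions: PPh3, DIAD, toluene, 0 °C to rt
Reagents that add atoms: none
Why: In the Mitsunobu reaction the acidic ortho-bromophenol displaces the oxyphosphonium-activated benzylic hydroxyl by SN2 with inversion, converting the (R) carbinol into the (S) aryl ether that becomes C2; the non-polar solvent and low temperature are chosen to disfavour ionisation and dehydration.

Step 10
Reactants: 14 (3S)-3-[6-bromo-3-(tert-butyldimethylsilyloxy)-2-geranylphenoxy]-3-[4-(tert-butyldimethylsilyloxy)phenyl]-N-methoxy-N-methylpropanamide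
Product: 17 (2S)-7-(tert-butyldimethylsilyloxy)-2-[4-(tert-butyldimethylsilyloxy)phenyl]-8-geranylchroman-4-one, via aryllithium 15 (not isolated), via lithium hemiaminal 16 (not isolated)
Conditions: t-BuLi (2.05 equiv), THF/Et2O, −100 °C; then AcOH in THF, −100 to −20 °C; pH 7 buffer
Reagents that add atoms: none
Why: At −100 °C t-BuLi should exchange the bromine at the future C4a faster than it deprotonates or adds to the amide (the second equivalent destroys the tert-butyl bromide formed), and the aryllithium 15 then attacks the tethered N-methoxy-N-methylamide carbonyl. This is a Parham cyclisation, the closest known reaction type being halogen–lithium exchange of ortho-halophenyl ethers followed by acylation on a tethered amide to give chroman-4-ones. Ring C is closed in a 6-exo-trig mode with formation of the C4–C4a bond. No stereocentre is created in the product; C2 is untouched, and the chelated lithium hemiaminal 16 keeps C4 tetrahedral until the cold acetic acid quench, so no enolisable ketone meets base that could expel the C2 aryloxide and open or racemise the ring. The selectivity needed is exchange and intramolecular acylation over deprotonation alpha to the amide, and it is secured by the very low temperature, the fast exchange of an aryl bromide next to oxygen and the short tether that makes acylation intramolecular. The geranyl alkenes and both aryl silyl ethers (the C7 one para, not ortho, to the lithiated carbon, so no silyl migration) should be inert.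

Step 11
Reactants: 17 (2S)-7-(tert-butyldimethylsilyloxy)-2-[4-(tert-butyldimethylsilyloxy)phenyl]-8-geranylchroman-4-one
Product: 18 (2S)-7,4'-dihydroxy-8-geranylflavanone
Conditions: TBAF, AcOH, THF, 0 °C
Reagents that add atoms: none
Why: Fluoride cleaves both aryl silyl ethers, and the acetic acid buffer protonates the phenoxides as they form, so the flavanone is not exposed to the base that would open ring C to the chalcone and erode the C2 configuration.

**Compound list**
1 | resorcinol | Oc1cccc(O)c1 | starting material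
2 | 1,3-bis(methoxymethoxy)benzene | COCOc1cccc(OCOC)c1 | intermediate
3 | geranyl bromide, (2E)-1-bromo-3,7-dimethylocta-2,6-diene | CC(C)=CCC/C(C)=C/CBr | starting material
4 | 2-lithio-1,3-bis(methoxymethoxy)benzene | COCOc1cccc(OCOC)c1[Li] | intermediate
5 | 2-geranyl-1,3-bis(methoxymethoxy)benzene | CC(C)=CCC/C(C)=C/Cc1c(OCOC)cccc1OCOC | intermediate
6 | 4-lithio-2-geranyl-1,3-bis(methoxymethoxy)benzene | CC(C)=CCC/C(C)=C/Cc1c(OCOC)ccc([Li])c1OCOC | intermediate
7 | 1-bromo-3-geranyl-2,4-bis(methoxymethoxy)benzene | CC(C)=CCC/C(C)=C/Cc1c(OCOC)ccc(Br)c1OCOC | intermediate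
8 | 4-bromo-2-geranylbenzene-1,3-diol | CC(C)=CCC/C(C)=C/Cc1c(O)ccc(Br)c1O | intermediate
9 | 6-bromo-3-(tert-butyldimethylsilyloxy)-2-geranylphenol | CC(C)=CCC/C(C)=C/Cc1c(O[Si](C)(C)C(C)(C)C)ccc(Br)c1O | intermediate
10 | ethyl 3-(4-hydroxyphenyl)-3-oxopropanoate | CCOC(=O)CC(=O)c1ccc(O)cc1 | starting material
11 | ethyl 3-[4-(tert-butyldimethylsilyloxy)phenyl]-3-oxopropanoate | CCOC(=O)CC(=O)c1ccc(O[Si](C)(C)C(C)(C)C)cc1 | intermediate
12 | ethyl (3R)-3-[4-(tert-butyldimethylsilyloxy)phenyl]-3-hydroxypropanoate | CCOC(=O)C[C@@H](O)c1ccc(O[Si](C)(C)C(C)(C)C)cc1 | intermediate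
13 | (3R)-3-[4-(tert-butyldimethylsilyloxy)phenyl]-3-hydroxy-N-methoxy-N-methylpropanamide | CON(C)C(=O)C[C@@H](O)c1ccc(O[Si](C)(C)C(C)(C)C)cc1 | intermediate
14 | (3S)-3-[6-bromo-3-(tert-butyldimethylsilyloxy)-2-geranylphenoxy]-3-[4-(tert-butyldimethylsilyloxy)phenyl]-N-methoxy-N-methylpropanamide | CC(C)=CCC/C(C)=C/Cc1c(O[Si](C)(C)C(C)(C)C)ccc(Br)c1O[C@H](c1ccc(O[Si](C)(C)C(C)(C)C)cc1)CC(=O)N(C)OC | intermediate
15 | aryllithium from 14 (lithium in place of bromine at the future C4a) | CC(C)=CCC/C(C)=C/Cc1c(O[Si](C)(C)C(C)(C)C)ccc([Li])c1O[C@H](c1ccc(O[Si](C)(C)C(C)(C)C)cc1)CC(=O)N(C)OC | intermediate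
16 | lithium hemiaminal: lithium (2S)-7-(tert-butyldimethylsilyloxy)-2-[4-(tert-butyldimethylsilyloxy)phenyl]-8-geranyl-4-[methoxy(methyl)amino]chroman-4-olate (C4 configuration undefined) | CC(C)=CCC/C(C)=C/Cc1c(O[Si](C)(C)C(C)(C)C)ccc2c1O[C@H](c1ccc(O[Si](C)(C)C(C)(C)C)cc1)CC2(O[Li])N(C)OC | intermediate
17 | (2S)-7-(tert-butyldimethylsilyloxy)-2-[4-(tert-butyldimethylsilyloxy)phenyl]-8-geranylchroman-4-one | CC(C)=CCC/C(C)=C/Cc1c(O[Si](C)(C)C(C)(C)C)ccc2c1O[C@H](c1ccc(O[Si](C)(C)C(C)(C)C)cc1)CC2=O | intermediate
18 | (2S)-7,4'-dihydroxy-8-geranylflavanone | CC(C)=CCC/C(C)=C/Cc1c(O)ccc2c1O[C@H](c1ccc(O)cc1)CC2=O | target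

**Step count**
Total: 11 steps. Longest linear sequence: 8 steps (steps 1–5, 9, 10, 11, from resorcinol). The side branch (steps 6–8) joins at step 9.

**Steps most likely to fail**

Step 10. The risk is deprotonation alpha to the amide (by t-BuLi, or by proton transfer to the aryllithium) followed by expulsion of the aryloxide from C2, or addition of t-BuLi to the amide, in place of exchange and ring closure. The fallback reverses the order in which the two bonds of ring C are made: C4–C4a is formed intermolecularly and O1–C2 is closed last by an intramolecular Mitsunobu reaction with inversion. It sets out from 9 and 13 and returns at 17.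
- Alcohol 13 is silylated (Et3SiCl, imidazole, CH2Cl2) to (3R)-3-[4-(tert-butyldimethylsilyloxy)phenyl]-N-methoxy-N-methyl-3-(triethylsilyloxy)propanamide F1.
- Phenol 9 is treated with t-BuLi (3 equiv, THF, −78 °C), which removes the hydroxyl proton and exchanges the bromine, giving lithium 3-(tert-butyldimethylsilyloxy)-2-geranyl-6-lithiophenoxide F2.
- Addition of F1, warming to 0 °C and an NH4Cl quench should give (3R)-1-[4-(tert-butyldimethylsilyloxy)-3-geranyl-2-hydroxyphenyl]-3-[4-(tert-butyldimethylsilyloxy)phenyl]-3-(triethylsilyloxy)propan-1-one F3. The electrophile carries no β-aryloxy leaving group at this stage.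
- The triethylsilyl ether is removed with PPTS in MeOH at 0 °C, which aryl TBS ethers tolerate, to give (3R)-1-[4-(tert-butyldimethylsilyloxy)-3-geranyl-2-hydroxyphenyl]-3-[4-(tert-butyldimethylsilyloxy)phenyl]-3-hydroxypropan-1-one F4.
- PPh3 and DIAD in toluene at 0 °C then close ring C by displacement of the activated benzylic hydroxyl by the ortho phenol with inversion, (R) to (S), giving 17 ahead of step 11.

Step 9. The risks are slow reaction at a phenol with two ortho substituents, dehydration of the activated β-hydroxy amide to the cinnamamide, and partial ionisation of the electron-rich benzylic oxyphosphonium with erosion of configuration. The fallback uses an alcohol partner without the acidifying carbonyl, so dehydration to a conjugated amide is no longer possible and more forcing (concentrated) Mitsunobu conditions can be used; the carbonyl is built after the ether. It sets out from 12 and 9 and returns at 14.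
- Ester 12 is reduced (LiBH4, THF) to (1R)-1-[4-(tert-butyldimethylsilyloxy)phenyl]propane-1,3-diol F5.
- The primary hydroxyl is acylated selectively (pivaloyl chloride, pyridine, CH2Cl2, 0 °C) to (3R)-3-[4-(tert-butyldimethylsilyloxy)phenyl]-3-hydroxypropyl pivalate F6.
- Mitsunobu etherification with 9 (PPh3, DIAD, toluene) gives, with inversion, (3S)-3-[6-bromo-3-(tert-butyldimethylsilyloxy)-2-geranylphenoxy]-3-[4-(tert-butyldimethylsilyloxy)phenyl]propyl pivalate F7.
- Reductive removal of the pivalate (i-Bu2AlH, CH2Cl2, −78 °C) gives (3S)-3-[6-bromo-3-(tert-butyldimethylsilyloxy)-2-geranylphenoxy]-3-[4-(tert-butyldimethylsilyloxy)phenyl]propan-1-ol F8.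
- Oxidation with TEMPO (catalytic) and PhI(OAc)2 in MeCN/water passes through (3S)-3-[6-bromo-3-(tert-butyldimethylsilyloxy)-2-geranylphenoxy]-3-[4-(tert-butyldimethylsilyloxy)phenyl]propanal F9 to (3S)-3-[6-bromo-3-(tert-butyldimethylsilyloxy)-2-geranylphenoxy]-3-[4-(tert-butyldimethylsilyloxy)phenyl]propanoic acid F10.
- Activation with carbonyldiimidazole and addition of MeNHOMe·HCl gives 14.

Step 5. The risk is silylation at the wrong oxygen (the more acidic hydroxyl next to bromine) or at both, giving a regioisomeric or over-protected phenol. The fallback differentiates the two oxygens before the bromine is introduced, so that the remaining MOM group alone decides where the bromine goes. It sets out from 5 and returns at 9.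
- Methanolysis of 5 (HCl, MeOH, rt) is stopped at partial conversion to give 2-geranyl-3-(methoxymethoxy)phenol F11. Only one mono-deprotected product is possible because 5 is symmetrical, and recovered 5 is recycled.
- Silylation (TBSCl, imidazole, DMF) gives tert-butyl[2-geranyl-3-(methoxymethoxy)phenoxy]dimethylsilane F12.
- Lithiation with s-BuLi/TMEDA (THF, −78 °C) can only occur next to the OMOM group and gives 1-(tert-butyldimethylsilyloxy)-2-geranyl-4-lithio-3-(methoxymethoxy)benzene F13.
- BrCCl2CCl2Br converts F13 into 1-bromo-4-(tert-butyldimethylsilyloxy)-3-geranyl-2-(methoxymethoxy)benzene F14.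
- Selective removal of the MOM group with ZnBr2 and propane-1-thiol (CH2Cl2, 0 °C), conditions that leave the aryl silyl ether and the alkenes alone, gives 9.

**Further compounds**
F1 | step 10 | (3R)-3-[4-(tert-butyldimethylsilyloxy)phenyl]-N-methoxy-N-methyl-3-(triethylsilyloxy)propanamide | CON(C)C(=O)C[C@@H](O[Si](CC)(CC)CC)c1ccc(O[Si](C)(C)C(C)(C)C)cc1
F2 | step 10 | lithium 3-(tert-butyldimethylsilyloxy)-2-geranyl-6-lithiophenoxide | CC(C)=CCC/C(C)=C/Cc1c(O[Si](C)(C)C(C)(C)C)ccc([Li])c1O[Li]
F3 | step 10 | (3R)-1-[4-(tert-butyldimethylsilyloxy)-3-geranyl-2-hydroxyphenyl]-3-[4-(tert-butyldimethylsilyloxy)phenyl]-3-(triethylsilyloxy)propan-1-one | CC(C)=CCC/C(C)=C/Cc1c(O[Si](C)(C)C(C)(C)C)ccc(C(=O)C[C@@H](O[Si](CC)(CC)CC)c2ccc(O[Si](C)(C)C(C)(C)C)cc2)c1O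
F4 | step 10 | (3R)-1-[4-(tert-butyldimethylsilyloxy)-3-geranyl-2-hydroxyphenyl]-3-[4-(tert-butyldimethylsilyloxy)phenyl]-3-hydroxypropan-1-one | CC(C)=CCC/C(C)=C/Cc1c(O[Si](C)(C)C(C)(C)C)ccc(C(=O)C[C@@H](O)c2ccc(O[Si](C)(C)C(C)(C)C)cc2)c1O
F5 | step 9 | (1R)-1-[4-(tert-butyldimethylsilyloxy)phenyl]propane-1,3-diol | OCC[C@@H](O)c1ccc(O[Si](C)(C)C(C)(C)C)cc1
F6 | step 9 | (3R)-3-[4-(tert-butyldimethylsilyloxy)phenyl]-3-hydroxypropyl pivalate | CC(C)(C)C(=O)OCC[C@@H](O)c1ccc(O[Si](C)(C)C(C)(C)C)cc1
F7 | step 9 | (3S)-3-[6-bromo-3-(tert-butyldimethylsilyloxy)-2-geranylphenoxy]-3-[4-(tert-butyldimethylsilyloxy)phenyl]propyl pivalate | CC(C)=CCC/C(C)=C/Cc1c(O[Si](C)(C)C(C)(C)C)ccc(Br)c1O[C@H](c1ccc(O[Si](C)(C)C(C)(C)C)cc1)CCOC(=O)C(C)(C)C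
F8 | step 9 | (3S)-3-[6-bromo-3-(tert-butyldimethylsilyloxy)-2-geranylphenoxy]-3-[4-(tert-butyldimethylsilyloxy)phenyl]propan-1-ol | CC(C)=CCC/C(C)=C/Cc1c(O[Si](C)(C)C(C)(C)C)ccc(Br)c1O[C@H](c1ccc(O[Si](C)(C)C(C)(C)C)cc1)CCO
F9 | step 9 | (3S)-3-[6-bromo-3-(tert-butyldimethylsilyloxy)-2-geranylphenoxy]-3-[4-(tert-butyldimethylsilyloxy)phenyl]propanal | CC(C)=CCC/C(C)=C/Cc1c(O[Si](C)(C)C(C)(C)C)ccc(Br)c1O[C@H](c1ccc(O[Si](C)(C)C(C)(C)C)cc1)CC=O
F10 | step 9 | (3S)-3-[6-bromo-3-(tert-butyldimethylsilyloxy)-2-geranylphenoxy]-3-[4-(tert-butyldimethylsilyloxy)phenyl]propanoic acid | CC(C)=CCC/C(C)=C/Cc1c(O[Si](C)(C)C(C)(C)C)ccc(Br)c1O[C@H](c1ccc(O[Si](C)(C)C(C)(C)C)cc1)CC(=O)O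
F11 | step 5 | 2-geranyl-3-(methoxymethoxy)phenol | CC(C)=CCC/C(C)=C/Cc1c(O)cccc1OCOC
F12 | step 5 | tert-butyl[2-geranyl-3-(methoxymethoxy)phenoxy]dimethylsilane | CC(C)=CCC/C(C)=C/Cc1c(O[Si](C)(C)C(C)(C)C)cccc1OCOC
F13 | step 5 | 1-(tert-butyldimethylsilyloxy)-2-geranyl-4-lithio-3-(methoxymethoxy)benzene | CC(C)=CCC/C(C)=C/Cc1c(O[Si](C)(C)C(C)(C)C)ccc([Li])c1OCOC
F14 | step 5 | 1-bromo-4-(tert-butyldimethylsilyloxy)-3-geranyl-2-(methoxymethoxy)benzene | CC(C)=CCC/C(C)=C/Cc1c(O[Si](C)(C)C(C)(C)C)ccc(Br)c1OCOC
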